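**Strategy**

Atoms are numbered C1 (ester carbon) to C15 along the chain; the ring is O1, O2, C3, C4, C5, C6. Everything rests on cutting O1–C6. The target is a γ-peroxy ketone, O1–C6–C7–C8–C9=O, the retron of a homo-conjugate addition, so C6, C7 and C8 are tied into a cyclopropane that carries the C9 ketone. In the key step the C3 hydroperoxide opens this cyclopropyl ketone at its quaternary carbon C6 with inversion: one isomerisation closes the dioxane, sets C6 and unveils the C7–C8–C9 keto chain. The precursor is an acyclic hydroperoxide with a geraniol-derived enantioenriched cyclopropane.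

Key step: step 11

Remark: the facial sense of the two chiral reagents (steps 1 and 7) is taken from their established models and, should either run the other way, its enantiomer is used; C8 ceases to be a stereocentre in step 11, so its epimerisation on the way is of no consequence.

**Route**

Step 1
Reactants: 1 geraniol
Product: 2 [(1S,2S)-2-methyl-2-(4-methylpent-3-en-1-yl)cyclopropyl]methanol
Conditions: Et2Zn, CH2I2, DME, CH2Cl2, −10 °C; (4R,5R)-2-butyl-N,N,N′,N′-tetramethyl-1,3,2-dioxaborolane-4,5-dicarboxamide (1.2 equiv), −10 °C → rt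
Reagents that add atoms: diiodomethane, ICI
Why: Charette asymmetric Simmons–Smith cyclopropanation, in which the zinc alkoxide bound to the chiral dioxaborolane should deliver CH2 (the future C7) to the Si face of the carbinol-bearing alkene carbon of the allylic alkene only, setting C6 and C8 stereospecifically from the E alkene and sparing the remote alkene.

Step 2
Reactants: 2 cyclopropylmethanol
Product: 3 (1S,2S)-2-methyl-2-(4-methylpent-3-en-1-yl)cyclopropane-1-carboxylic acid
Conditions: TEMPO (cat.), PhI(OAc)2, MeCN/H2O, rt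
Reagents that add atoms: water, O
Why: nitroxyl-mediated oxidation of a primary alcohol through the aldehyde hydrate to the acid, conditions that should leave the trisubstituted alkene and the cyclopropane untouched.

Step 3
Reactants: 3 cyclopropanecarboxylic acid
Product: 5 isopropyl ketone 2-methyl-1-[(1S,2S)-2-methyl-2-(4-methylpent-3-en-1-yl)cyclopropyl]propan-1-one, via dilithium gem-diolate 4 (not isolated)
Conditions: i-PrLi (2.2 equiv), Et2O, −78 → 0 °C; then aq. HCl
Reagents that add atoms: isopropyllithium, [Li]C(C)C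
Why: ketone synthesis from a carboxylic acid and two equivalents of an organolithium, in which the gem-diolate should not collapse before the quench, so that no tertiary alcohol forms.

Step 4
Reactants: 6 2-(3-chloropropyl)-2-methyl-1,3-dioxolane
Product: 7 2-(3-iodopropyl)-2-methyl-1,3-dioxolane
Conditions: NaI, acetone, reflux
Reagents that add atoms: sodium iodide, [Na+].[I-]
Why: Finkelstein halide exchange, driven by precipitation of NaCl, to give the more reactive alkylating agent.

Step 5
Reactants: 5 isopropyl ketone; 7 iodide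
Product: 9 2,2-dimethyl-1-[(1S,2S)-2-methyl-2-(4-methylpent-3-en-1-yl)cyclopropyl]-5-(2-methyl-1,3-dioxolan-2-yl)pentan-1-one, via lithium enolate 8 (not isolated)
Conditions: LiN(i-Pr)2 (from i-Pr2NH, n-BuLi), THF, −78 → 0 °C; then 7, DMPU, −78 °C → rt
Reagents that add atoms: none
Why: enolate alkylation, in which the base should remove the isopropyl methine hydrogen (the cyclopropyl α-hydrogen is kinetically non-acidic because its enolate would be an alkylidenecyclopropane) and SN2 attack on the primary iodide builds the quaternary C10.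

Step 6
Reactants: 9 alkene
Product: 11 aldehyde 3-[(1S,2S)-2-[2,2-dimethyl-5-(2-methyl-1,3-dioxolan-2-yl)pentanoyl]-1-methylcyclopropyl]propanal, via ozonide 10 (not isolated)
Conditions: O3, CH2Cl2, −78 °C; then Me2S, −78 °C → rt
Reagents that add atoms: ozone, [O-][O+]=O
Why: ozonolysis of the only alkene with reductive work-up should unveil C3 as the aldehyde, the ketone, ketal and cyclopropane being inert to ozone.

Step 7
Reactants: 11 aldehyde
Product: 13 syn homoallylic alcohol 1-[(1S,2S)-2-[(3R,4R)-3-hydroxy-4-methylhex-5-en-1-yl]-2-methylcyclopropyl]-2,2-dimethyl-5-(2-methyl-1,3-dioxolan-2-yl)pentan-1-one, via borinate ester 12 (not isolated)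
Conditions: cis-2-butene, KOt-Bu, n-BuLi, THF, −78 → −45 °C; (−)-Ipc2BOMe, −78 °C; BF3·OEt2; then 11, −78 °C; then NaOH, H2O2, rt
Reagents that add atoms: cis-but-2-ene, C/C=C\C (transferred as (Z)-crotyldiisopinocampheylborane, C/C=C\CB([C@@H]1C[C@@H]2C[C@@H](C2(C)C)[C@H]1C)[C@@H]1C[C@@H]2C[C@@H](C2(C)C)[C@H]1C)
Why: Brown asymmetric crotylboration, in which the Z-crotyl group in a chair Zimmerman–Traxler transition state should give the syn relation of C2 and C3 and the isopinocampheyl groups of the (+)-α-pinene series select the aldehyde face that gives the (R)-carbinol, under reagent control and with the hindered ketone left alone.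

Step 8
Reactants: 14 3,4-dihydro-2H-pyran
Product: 15 2-hydroperoxytetrahydropyran (racemic)
Conditions: 50% aq. H2O2, H2SO4 (cat.), 0 °C
Reagents that add atoms: hydrogen peroxide, OO
Why: acid-catalysed Markovnikov addition of H2O2 to the enol ether through its oxocarbenium ion, the standard preparation of this protected hydroperoxide.

Step 9
Reactants: 13 syn alcohol; 15 2-hydroperoxytetrahydropyran
Product: 17 tetrahydropyranyl peroxide 1-[(1S,2S)-2-[(3S,4R)-4-methyl-3-(oxan-2-ylperoxy)hex-5-en-1-yl]-2-methylcyclopropyl]-2,2-dimethyl-5-(2-methyl-1,3-dioxolan-2-yl)pentan-1-one, via triflate 16 (not isolated)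
Conditions: Tf2O, 2,6-lutidine, CH2Cl2, −78 °C; then 15, KOt-Bu, THF, −78 → 0 °C
Reagents that add atoms: none
Why: alkylation of a monoperoxyacetal anion by a secondary alkyl triflate, an SN2 displacement by a weakly basic α-effect nucleophile that should invert C3 and so give the (3S) peroxide anti to the C2 methyl group.

Step 10
Reactants: 17 tetrahydropyranyl peroxide
Product: 18 hydroperoxide 1-[(1S,2S)-2-[(3S,4R)-3-hydroperoxy-4-methylhex-5-en-1-yl]-2-methylcyclopropyl]-2,2-dimethylheptane-1,6-dione
Conditions: TsOH·H2O (cat.), THF/H2O, rt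
Reagents that add atoms: water, O
Why: acid-catalysed hydrolysis of the peroxyacetal and of the dioxolane should free the hydroperoxide and the C14 methyl ketone in one operation without touching the O–O bond or the stereocentres.

Step 11
Reactants: 18 hydroperoxide
Product: 20 dioxane 1-[(3R,6S)-6-[(2R)-but-3-en-2-yl]-3-methyl-1,2-dioxan-3-yl]-4,4-dimethylnonane-3,8-dione, via enol 19 (not isolated)
Conditions: Sc(OTf)3 (10 mol %), CH2Cl2, −20 → 0 °C
Reagents that add atoms: none
Why: Proposed new method: Sc(OTf)3 binds the C9 carbonyl of 18 and polarises the C6–C8 bond of the cyclopropane, the terminal oxygen of the C3 hydroperoxide then attacks the tertiary carbon C6 from the side opposite C8 while C8–C9 leaves as the enolate, which takes up the hydroperoxide proton to give enol 19 and, by tautomerisation, ketone 20, a catalytic isomerisation with no by-product. The closest known reactions are the stereoinvertive substitution at the quaternary carbon of cyclopropyl ketones by silyl halides or azide, the homo-conjugate addition of oxygen nucleophiles to donor–acceptor cyclopropanes and the Lewis-acid opening of oxetanes and epoxides by hydroperoxides to 1,2-dioxanes. The dioxane closes in the 6-exo-tet mode, the breaking C6–C8 bond lying outside the new ring. C6 is the only stereocentre formed and is fixed by inversion of the cyclopropane carbon set in step 1, C2 and C3 are spectators and C8 ends as a CH2 group. The step needs attack at C6 and not at C7, and must outrun ring expansion by the carbonyl oxygen (Cloke–Wilson), acid fragmentation of the hydroperoxide and free-cation formation; the tertiary nature of C6, the six-membered transition state, the non-polar solvent and the low temperature should secure this.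

Step 12
Reactants: 20 vinyl dioxane
Product: 21 (2S)-2-[(3S,6R)-6-(4,4-dimethyl-3,8-dioxononyl)-6-methyl-1,2-dioxan-3-yl]propanoic acid
Conditions: RuCl3·xH2O (cat.), NaIO4, CCl4/MeCN/H2O, rt
Reagents that add atoms: sodium periodate, [Na+].[O-]I(=O)(=O)=O; water, O
Why: RuO4-catalysed oxidative cleavage of the terminal alkene to the acid with loss of one carbon, an oxidation to which dialkyl peroxides and ketones should be inert and which is not basic enough to epimerise C2.

Step 13
Reactants: 21 acid
Product: 22 diacarperoxide B, methyl (2S)-2-[(3S,6R)-6-(4,4-dimethyl-3,8-dioxononyl)-6-methyl-1,2-dioxan-3-yl]propanoate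
Conditions: Me3SiCHN2, MeOH/toluene, 0 °C
Reagents that add atoms: (trimethylsilyl)diazomethane, C[Si](C)(C)C=[N+]=[N-]
Why: esterification with a diazomethane equivalent under neutral conditions, which should avoid base-induced retro-oxa-Michael opening or Kornblum–DeLaMare cleavage of the β-peroxy ester.

**Compound list**

1 | geraniol, (2E)-3,7-dimethylocta-2,6-dien-1-ol | CC(C)=CCC/C(C)=C/CO | starting material
2 | [(1S,2S)-2-methyl-2-(4-methylpent-3-en-1-yl)cyclopropyl]methanol | OC[C@H]1C[C@]1(C)CCC=C(C)C | intermediate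
3 | (1S,2S)-2-methyl-2-(4-methylpent-3-en-1-yl)cyclopropane-1-carboxylic acid | OC(=O)[C@H]1C[C@]1(C)CCC=C(C)C | intermediate
4 | dilithium gem-diolate of ketone 5 | [Li+].[Li+].[O-]C([O-])(C(C)C)[C@H]1C[C@]1(C)CCC=C(C)C | intermediate (not isolated)
5 | 2-methyl-1-[(1S,2S)-2-methyl-2-(4-methylpent-3-en-1-yl)cyclopropyl]propan-1-one | CC(C)C(=O)[C@H]1C[C@]1(C)CCC=C(C)C | intermediate
6 | 2-(3-chloropropyl)-2-methyl-1,3-dioxolane | CC1(CCCCl)OCCO1 | starting material
7 | 2-(3-iodopropyl)-2-methyl-1,3-dioxolane | CC1(CCCI)OCCO1 | intermediate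
8 | lithium enolate of ketone 5 | [Li+].[O-]C(=C(C)C)[C@H]1C[C@]1(C)CCC=C(C)C | intermediate (not isolated)
9 | 2,2-dimethyl-1-[(1S,2S)-2-methyl-2-(4-methylpent-3-en-1-yl)cyclopropyl]-5-(2-methyl-1,3-dioxolan-2-yl)pentan-1-one | CC1(CCCC(C)(C)C(=O)[C@H]2C[C@]2(C)CCC=C(C)C)OCCO1 | intermediate
10 | ozonide of 9 (3,3-dimethyl-1,2,4-trioxolane at the former alkene, both epimers at the acetal carbon) | CC1(C)OOC(CC[C@@]2(C)C[C@@H]2C(=O)C(C)(C)CCCC3(C)OCCO3)O1 | intermediate (not isolated)
11 | 3-[(1S,2S)-2-[2,2-dimethyl-5-(2-methyl-1,3-dioxolan-2-yl)pentanoyl]-1-methylcyclopropyl]propanal | O=CCC[C@@]1(C)C[C@@H]1C(=O)C(C)(C)CCCC2(C)OCCO2 | intermediate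
12 | diisopinocampheylborinate ester of alcohol 13 | C=C[C@@H](C)[C@H](OB([C@@H]3C[C@@H]4C[C@@H](C4(C)C)[C@H]3C)[C@@H]3C[C@@H]4C[C@@H](C4(C)C)[C@H]3C)CC[C@@]1(C)C[C@@H]1C(=O)C(C)(C)CCCC2(C)OCCO2 | intermediate (not isolated)
13 | 1-[(1S,2S)-2-[(3R,4R)-3-hydroxy-4-methylhex-5-en-1-yl]-2-methylcyclopropyl]-2,2-dimethyl-5-(2-methyl-1,3-dioxolan-2-yl)pentan-1-one | C=C[C@@H](C)[C@H](O)CC[C@@]1(C)C[C@@H]1C(=O)C(C)(C)CCCC2(C)OCCO2 | intermediate
14 | 3,4-dihydro-2H-pyran | C1=COCCC1 | starting material
15 | 2-hydroperoxytetrahydropyran (racemic) | OOC1CCCCO1 | intermediate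
16 | (3R,4R)-triflate of alcohol 13 | C=C[C@@H](C)[C@H](OS(=O)(=O)C(F)(F)F)CC[C@@]1(C)C[C@@H]1C(=O)C(C)(C)CCCC2(C)OCCO2 | intermediate (not isolated)
17 | 1-[(1S,2S)-2-[(3S,4R)-4-methyl-3-(oxan-2-ylperoxy)hex-5-en-1-yl]-2-methylcyclopropyl]-2,2-dimethyl-5-(2-methyl-1,3-dioxolan-2-yl)pentan-1-one (both epimers at the acetal carbon) | C=C[C@@H](C)[C@@H](OOC3CCCCO3)CC[C@@]1(C)C[C@@H]1C(=O)C(C)(C)CCCC2(C)OCCO2 | intermediate
18 | 1-[(1S,2S)-2-[(3S,4R)-3-hydroperoxy-4-methylhex-5-en-1-yl]-2-methylcyclopropyl]-2,2-dimethylheptane-1,6-dione | C=C[C@@H](C)[C@@H](OO)CC[C@@]1(C)C[C@@H]1C(=O)C(C)(C)CCCC(C)=O | intermediate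
19 | C8=C9 enol of dioxane 20 | C=C[C@@H](C)[C@@H]1CC[C@](C)(CC=C(O)C(C)(C)CCCC(C)=O)OO1 | intermediate (not isolated)
20 | 1-[(3R,6S)-6-[(2R)-but-3-en-2-yl]-3-methyl-1,2-dioxan-3-yl]-4,4-dimethylnonane-3,8-dione | C=C[C@@H](C)[C@@H]1CC[C@](C)(CCC(=O)C(C)(C)CCCC(C)=O)OO1 | intermediate
21 | (2S)-2-[(3S,6R)-6-(4,4-dimethyl-3,8-dioxononyl)-6-methyl-1,2-dioxan-3-yl]propanoic acid | OC(=O)[C@@H](C)[C@@H]1CC[C@](C)(CCC(=O)C(C)(C)CCCC(C)=O)OO1 | intermediate
22 | diacarperoxide B, methyl (2S)-2-[(3S,6R)-6-(4,4-dimethyl-3,8-dioxononyl)-6-methyl-1,2-dioxan-3-yl]propanoate | COC(=O)[C@@H](C)[C@@H]1CC[C@](C)(CCC(=O)C(C)(C)CCCC(C)=O)OO1 | target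

**Step count and risks**

Total step count: 13. Longest linear sequence: 11 steps (1, 2, 3, 5, 6, 7, 9, 10, 11, 12, 13); steps 4 and 8 make the two side reagents.

Steps most likely to fail:

1. Step 11 (Proposed new method). The activated cyclopropyl ketone may ring-expand through its own carbonyl oxygen, the secondary hydroperoxide may fragment under acid, or C6 may ionise fully so that stereospecificity is lost.

2. Step 9. The triflate may eliminate toward the conjugated diene, substitution at the β-branched carbon may be slow, and ionisation would erode the configuration at C3. Fallback, setting out from 11: (E)-crotylboration with the enantiomeric borane (from (+)-Ipc2BOMe) would give the anti alcohol F1. Appel bromination (PPh3, CBr4) with inversion would give the bromide F2. Silver-assisted perhydrolysis (AgOTf, anhydrous H2O2 in Et2O), a non-basic substitution again with inversion, would give the hydroperoxy ketal F3. The hydrolysis conditions of step 10 would then bring it back to the route at 18.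

3. Step 12. RuO4 may over-oxidise the C–H next to the peroxide oxygen or degrade the keto chain before the alkene is fully cleaved. Fallback, setting out from 20: ozonolysis (O3, CH2Cl2, −78 °C; Me2S) would give the aldehyde F4, and chlorite oxidation (NaClO2, NaH2PO4, 2-methyl-2-butene, t-BuOH/H2O) would come back to the route at 21.

**Further compounds**

F1 | step 9 | 1-[(1S,2S)-2-[(3S,4R)-3-hydroxy-4-methylhex-5-en-1-yl]-2-methylcyclopropyl]-2,2-dimethyl-5-(2-methyl-1,3-dioxolan-2-yl)pentan-1-one | C=C[C@@H](C)[C@@H](O)CC[C@@]1(C)C[C@@H]1C(=O)C(C)(C)CCCC2(C)OCCO2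
F2 | step 9 | 1-[(1S,2S)-2-[(3R,4R)-3-bromo-4-methylhex-5-en-1-yl]-2-methylcyclopropyl]-2,2-dimethyl-5-(2-methyl-1,3-dioxolan-2-yl)pentan-1-one | C=C[C@@H](C)[C@H](Br)CC[C@@]1(C)C[C@@H]1C(=O)C(C)(C)CCCC2(C)OCCO2
F3 | step 9 | 1-[(1S,2S)-2-[(3S,4R)-3-hydroperoxy-4-methylhex-5-en-1-yl]-2-methylcyclopropyl]-2,2-dimethyl-5-(2-methyl-1,3-dioxolan-2-yl)pentan-1-one | C=C[C@@H](C)[C@@H](OO)CC[C@@]1(C)C[C@@H]1C(=O)C(C)(C)CCCC2(C)OCCO2
F4 | step 12 | (2S)-2-[(3S,6R)-6-(4,4-dimethyl-3,8-dioxononyl)-6-methyl-1,2-dioxan-3-yl]propanal | O=C[C@@H](C)[C@@H]1CC[C@](C)(CCC(=O)C(C)(C)CCCC(C)=O)OO1
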